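**Retrosynthetic overview**

1. Ester C–O bond first: chloroketone 1 + 4-hydroxybenzoic acid 2 ⇒ phenacyl ester 3, so the acyl group sits on the future O3 from the start and no protecting groups are needed.
2. Ring C (C3–C4 and O1–C2 bonds): 3 + 2,4,6-trihydroxybenzaldehyde 4 ⇒ chalcone 5 ⇒ flavylium chloride 6. Ring C is made flat, achiral and aromatic.
3. Key step: enantioselective dearomatising hydrogenation of the pyrylium ring of 6 (through 7 and 8) gives target 9, creating C2–H, C3–H, C4–H2 and both stereocentres in one operation.
4. Ring order: ring A, ring B and the benzoate ring are bought as simple arenes; ring C is the only ring formed.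

Assumption: 1, 2 and 4 are bought as such, and the ligand in step 3 is the enantiomer that gives (2R,3R), to be identified from the first run.

**Step 1**
Reactants: 1 2-chloro-1-(3,4-dihydroxyphenyl)ethanone; 2 4-hydroxybenzoic acid
Product: 3 2-(3,4-dihydroxyphenyl)-2-oxoethyl 4-hydroxybenzoate
Conditions: 2 (1.3 equiv), KHCO3 (1.1 equiv), KI (0.1 equiv), EtOH, 70 °C, 6 h
Reagents that add atoms: none
Why: Phenacyl ester formation by SN2 displacement of the activated α-chloroketone chloride by carboxylate (Finkelstein-assisted through the iodoketone); in ethanol with one equivalent of bicarbonate only the carboxylic acid (pKa about 4.5) is ionised while the phenols (pKa about 8 to 9) stay protonated, as in the classical acetate displacement on this same chloroketone; no stereocentre.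

**Step 2**
Reactants: 3 2-(3,4-dihydroxyphenyl)-2-oxoethyl 4-hydroxybenzoate; 4 2,4,6-trihydroxybenzaldehyde
Product: 6 3-O-(4-hydroxybenzoyl)cyanidin chloride, via chalcone 5 (not isolated)
Conditions: HCl (g, saturated), dry EtOAc, 0 °C then 4 °C, 48 h; filter the red salt, wash with Et2O
Reagents that add atoms: hydrogen chloride, Cl
Why: Robinson flavylium (anthocyanidin) synthesis: acid-mediated aldol condensation of the aldehyde with the doubly activated CH2 of 3 gives the ortho-hydroxychalcone 5, which cyclises onto the ketone and dehydrates to the aromatic benzopyrylium ring C that precipitates as its chloride, while anhydrous HCl leaves the ester intact; no stereocentre.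

**Step 3**
Reactants: 6 3-O-(4-hydroxybenzoyl)cyanidin chloride
Product: 9 (2R,3R)-epicatechin 3-O-p-hydroxybenzoate, via 4H-flavene 7 (not isolated), via flavan-2-ylium chloride 8 (not isolated)
Conditions: H2 (50 bar), [{Ir(H)(SegPhos)}2(μ-Cl)3]Cl (2 mol %; ligand enantiomer chosen for the required 2R,3R configuration), CF3CH2OH/CH2Cl2 (1:1), 25 °C, 24 h
Reagents that add atoms: none
Why: Proposed new method: asymmetric ionic (outer-sphere) hydrogenation of a benzopyrylium salt, in which the chiral trivalent iridium hydride first delivers H− to C4 of the flavylium (no stereocentre, gives enol ether 7 and one equivalent of HCl), HCl reversibly protonates 7 at C3 to the 2-aryl oxocarbenium 8 so that C3 epimerises freely, and the second, enantio-determining hydride transfer to C2 takes place on one face of the matched C3 epimer, anti to the pseudo-axial 3-acyloxy group (A(1,2) strain with the coplanar 2-aryl ring, reinforced by acyloxonium participation), so both centres emerge 2,3-cis as (2R,3R) by dynamic kinetic resolution; the closest known reaction types are the iridium–diphosphine hydrogenation of quinolinium, isoquinolinium and pyridinium hydrohalides to cis-2,3-disubstituted products, the asymmetric ionic hydrogenation of benzo-fused cyclic oxocarbenium ions, and the racemic platinum-catalysed hydrogenation of cyanidin chloride to cis-configured (±)-epicatechin.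

**Compound list**

1 | 2-chloro-1-(3,4-dihydroxyphenyl)ethanone | O=C(CCl)c1ccc(O)c(O)c1 | starting material
2 | 4-hydroxybenzoic acid | O=C(O)c1ccc(O)cc1 | starting material
3 | 2-(3,4-dihydroxyphenyl)-2-oxoethyl 4-hydroxybenzoate | O=C(COC(=O)c1ccc(O)cc1)c1ccc(O)c(O)c1 | intermediate
4 | 2,4,6-trihydroxybenzaldehyde | O=Cc1c(O)cc(O)cc1O | starting material
5 | (E)-3-(3,4-dihydroxyphenyl)-3-oxo-1-(2,4,6-trihydroxyphenyl)prop-1-en-2-yl 4-hydroxybenzoate (chalcone; the isomer that cyclises is drawn) | O=C(c1ccc(O)c(O)c1)/C(OC(=O)c1ccc(O)cc1)=C\c1c(O)cc(O)cc1O | intermediate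
6 | 5,7-dihydroxy-2-(3,4-dihydroxyphenyl)-3-[(4-hydroxybenzoyl)oxy]chromenylium chloride (3-O-(4-hydroxybenzoyl)cyanidin chloride) | Oc1ccc(cc1)C(=O)Oc1cc2c(O)cc(O)cc2[o+]c1-c1ccc(O)c(O)c1.[Cl-] | intermediate
7 | 5,7-dihydroxy-2-(3,4-dihydroxyphenyl)-4H-chromen-3-yl 4-hydroxybenzoate (4H-flavene, achiral) | O=C(OC1=C(c2ccc(O)c(O)c2)Oc2cc(O)cc(O)c2C1)c1ccc(O)cc1 | intermediate
8 | (3R)-5,7-dihydroxy-2-(3,4-dihydroxyphenyl)-3-[(4-hydroxybenzoyl)oxy]-3,4-dihydrochromenylium chloride (flavan-2-ylium ion pair; C3 epimerises, reactive 3R epimer drawn) | O=C(O[C@@H]1Cc2c(O)cc(O)cc2[O+]=C1c1ccc(O)c(O)c1)c1ccc(O)cc1.[Cl-] | intermediate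
9 | (2R,3R)-2-(3,4-dihydroxyphenyl)-5,7-dihydroxy-3,4-dihydro-2H-chromen-3-yl 4-hydroxybenzoate (epicatechin 3-O-p-hydroxybenzoate) | O=C(O[C@@H]1Cc2c(O)cc(O)cc2O[C@@H]1c1ccc(O)c(O)c1)c1ccc(O)cc1 | target

**Total step count:** 3
**Longest linear sequence:** 3 steps (1 → 3 → 6 → 9)

**Steps most likely to fail, with fallbacks**

Step 3 (highest risk: activity of the iridium hydride towards the free-phenol flavylium salt, and the level of enantioselectivity). The fallback sets out from 6 and comes back at 9, replacing asymmetric catalysis by cis-selective heterogeneous reduction plus resolution. Compound 6 is hydrogenated over PtO2 under H2 (1 atm) in AcOH/EtOAc at 20 °C until two equivalents are taken up. Syn delivery of hydrogen from the catalyst surface gives only the 2,3-cis product, the racemic cis ester F1. The enantiomers of F1 are then separated by preparative chromatography on an amylose tris(3,5-dimethylphenylcarbamate) phase (supercritical CO2/MeOH with 0.1 % formic acid), and the (2R,3R) fraction is 9.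

Step 2 (self-condensation of the unprotected aldehyde 4 to xanthylium dyes, or low solubility in EtOAc). The fallback sets out from 3 and comes back at 6, closing ring C through the C4–C4a bond on the arene instead of the C3–C4 aldol bond. Compound 3 is heated with N,N-dimethylformamide dineopentyl acetal, a non-alkylating amide acetal, in THF/toluene at 70 °C to give the enaminone F2. F2 is then stirred with commercial phloroglucinol (benzene-1,3,5-triol) in HCl-saturated AcOH/EtOAc at 20 °C. The protonated vinylogous amide C-alkylates phloroglucinol, dimethylamine is lost, and cyclodehydration onto the ketone gives 6. No free trihydroxybenzaldehyde is ever present.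

Step 1 (competing phenoxide alkylation or oligomerisation of 1). The fallback sets out from 1 and comes back at 3, replacing the basic carboxylate displacement by a neutral redox condensation in which the nucleophile is selected by acidity. Compound 1 is heated with HCO2Na in EtOH/H2O at reflux; the formate ester F3 forms and is hydrolysed in the flask to the ketol F4. Mitsunobu esterification of the primary hydroxyl of F4 with 2 (PPh3, diisopropyl azodicarboxylate, THF, 0 to 20 °C) then gives 3. The carboxylic acid is by far the most acidic pronucleophile present, so the phenols are not alkylated.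

**Further compounds**

F1 | step 3 | racemic cis-2-(3,4-dihydroxyphenyl)-5,7-dihydroxy-3,4-dihydro-2H-chromen-3-yl 4-hydroxybenzoate (1:1 mixture of 2R,3R and 2S,3S) | O=C(O[C@@H]1Cc2c(O)cc(O)cc2O[C@@H]1c1ccc(O)c(O)c1)c1ccc(O)cc1.O=C(O[C@H]1Cc2c(O)cc(O)cc2O[C@H]1c1ccc(O)c(O)c1)c1ccc(O)cc1
F2 | step 2 | (Z)-1-(3,4-dihydroxyphenyl)-3-(dimethylamino)-1-oxoprop-2-en-2-yl 4-hydroxybenzoate | CN(C)/C=C(OC(=O)c1ccc(O)cc1)/C(=O)c1ccc(O)c(O)c1
F3 | step 1 | 2-(3,4-dihydroxyphenyl)-2-oxoethyl formate | O=COCC(=O)c1ccc(O)c(O)c1
F4 | step 1 | 1-(3,4-dihydroxyphenyl)-2-hydroxyethanone | O=C(CO)c1ccc(O)c(O)c1
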